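## Retrosynthetic overview

1. Target 19 ⇐ bis(benzyl ether) 18 ⇐ arylboronic acid 15 + 7-(benzyloxy)chromone 17: the flavanone C2–aryl bond comes from a catalyst-controlled conjugate arylation of the flat chromone, which sets the 2S centre last.
2. 15 ⇐ bromo alcohol 12 ⇐ 2,2-dimethylchroman-3-one 11 by oxazaborolidine-controlled reduction, which sets the 3S carbinol.
3. 11 ⇐ open-chain aldehyde / redox-active ester 10: the C2–C3 bond of the dihydropyran ring is formed in the ring closure, an NHC-catalysed decarboxylative radical acylation.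
4. Enabling feature: in the dihydropyran ring, C2 carries the ring oxygen O1 and two methyl groups, so it can be generated as a tertiary α-aryloxy radical by loss of CO2 from an aryloxyisobutyrate. C3 carries the hydroxyl next to benzylic C4, so it can enter at the aldehyde level from an ortho-allyl group, and the two arms sit ortho on the benzene ring, which makes their union a six-membered closure.
5. Ring order: the benzene ring is bought; the dihydropyran ring is closed in step 7; the benzopyranone bicycle of the flavanone is bought as the chromone and joined in step 11.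

Key step: step 7

Assumption: the facial sense of step 11 is taken from the established model for (S)-biaryl bisphosphine rhodium catalysts with cyclic enones, which maps onto 2S for a chromone; the antipodal ligand would be used if a model flavanone showed the opposite sense.

## Route

Step 1
Reactants: 1 2-(benzyloxy)phenol
Product: 2 2-(benzyloxy)-4-bromophenol
Conditions: NBS (1.0 equiv), MeCN, 0 °C
Reagents that add atoms: N-bromosuccinimide, O=C1CCC(=O)N1Br
Why: Electrophilic aromatic bromination, in which the free hydroxyl is the strongest director and its para position is open, as in the bromination of guaiacol.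

Step 2
Reactants: 2 2-(benzyloxy)-4-bromophenol
Product: 3 1-(allyloxy)-2-(benzyloxy)-4-bromobenzene
Conditions: allyl bromide, K2CO3, acetone, reflux
Reagents that add atoms: allyl bromide, C=CCBr
Why: Williamson ether synthesis on the phenoxide with a reactive primary allylic halide.

Step 3
Reactants: 3 1-(allyloxy)-2-(benzyloxy)-4-bromobenzene
Product: 5 2-allyl-6-(benzyloxy)-4-bromophenol, via dienone 4 (not isolated)
Conditions: N,N-diethylaniline, 190 °C
Reagents that add atoms: none
Why: Aromatic Claisen rearrangement, a [3,3]-sigmatropic shift of the allyl group to the only unsubstituted ortho carbon, followed by tautomerisation of the dienone to the phenol.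

Step 4
Reactants: 5 2-allyl-6-(benzyloxy)-4-bromophenol
Product: 7 2-[2-allyl-6-(benzyloxy)-4-bromophenoxy]-2-methylpropanoic acid, via ethyl ester 6 (not isolated)
Conditions: ethyl 2-bromo-2-methylpropanoate (3 equiv), Cs2CO3, DMF, 70 °C; then aq. NaOH, MeOH, 60 °C; aq. HCl
Reagents that add atoms: ethyl 2-bromo-2-methylpropanoate, CCOC(=O)C(C)(C)Br; sodium hydroxide, [Na+].[OH-]
Why: O-alkylation of the caesium phenoxide at the tertiary α-carbon of the bromo ester, the standard entry to aryloxyisobutyrates that tolerates ortho substituents, followed by saponification in the same pot.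

Step 5
Reactants: 7 2-[2-allyl-6-(benzyloxy)-4-bromophenoxy]-2-methylpropanoic acid
Product: 8 1,3-dioxoisoindolin-2-yl 2-[2-allyl-6-(benzyloxy)-4-bromophenoxy]-2-methylpropanoate
Conditions: N-hydroxyphthalimide, DIC, DMAP (cat.), CH2Cl2, rt
Reagents that add atoms: N-hydroxyphthalimide, O=C1c2ccccc2C(=O)N1O
Why: Carbodiimide (Steglich-type) esterification, routinely used to turn tertiary acids into redox-active N-acyloxyphthalimides.

Step 6
Reactants: 8 1,3-dioxoisoindolin-2-yl 2-[2-allyl-6-(benzyloxy)-4-bromophenoxy]-2-methylpropanoate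
Product: 10 1,3-dioxoisoindolin-2-yl 2-[2-(benzyloxy)-4-bromo-6-(2-oxoethyl)phenoxy]-2-methylpropanoate, via ozonide 9 (not isolated)
Conditions: O3 (1 equiv, indicator), CH2Cl2, −78 °C; then PPh3, −78 °C to rt
Reagents that add atoms: ozone, [O-][O+]=O
Why: Ozonolysis with reductive work-up, in which the terminal alkene should react much faster than the bromo-substituted arene and the active ester is inert under anhydrous conditions; the aldehyde is used at once.

Step 7
Reactants: 10 1,3-dioxoisoindolin-2-yl 2-[2-(benzyloxy)-4-bromo-6-(2-oxoethyl)phenoxy]-2-methylpropanoate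
Product: 11 8-(benzyloxy)-6-bromo-2,2-dimethylchroman-3-one
Conditions: 3-(2,6-diisopropylphenyl)-5,6,7,8-tetrahydro-4H-cyclohepta[d]thiazol-3-ium perchlorate (10 mol %), Cs2CO3 (20 mol %), DMSO (0.02 M), 60 °C, N2
Reagents that add atoms: none
Why: Radical NHC catalysis: the thiazol-2-ylidene adds to the aldehyde of 10, the deprotonated Breslow intermediate passes one electron to the N-acyloxyphthalimide in the same molecule, loss of phthalimide anion and CO2 leaves the tertiary α-aryloxy radical at C2 beside the persistent carbene-bound ketyl radical at C3, and their combination followed by release of the carbene should give ketone 11. The closest known reaction type is the intermolecular NHC-catalysed decarboxylative coupling of aliphatic aldehydes with tertiary alkyl N-acyloxyphthalimides to dialkyl ketones. The dihydropyranone ring closes by radical–radical combination in a 6-exo mode, C2 attacking the trigonal ketyl carbon C3 whose oxygen and carbene substituents stay outside the new ring. No stereocentre arises: C2 becomes the gem-dimethyl quaternary carbon and C3 is left as a ketone for reagent-controlled reduction in step 8. The step needs carbon–carbon cross-coupling of the two radicals and acyl-anion formation faster than enolisation of the arylacetaldehyde; the first is secured by the persistence of the ketyl radical and the ortho tether on the benzene ring, the second by substoichiometric Cs2CO3 and dilution.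

Step 8
Reactants: 11 8-(benzyloxy)-6-bromo-2,2-dimethylchroman-3-one
Product: 12 (3S)-8-(benzyloxy)-6-bromo-2,2-dimethylchroman-3-ol
Conditions: (R)-2-methyl-CBS-oxazaborolidine (15 mol %), BH3·SMe2, THF, −20 °C; MeOH quench
Reagents that add atoms: none
Why: Corey–Bakshi–Shibata reduction, in which the (R)-oxazaborolidine–borane complex binds the ketone with the bulky quaternary C2 side away from the catalyst and delivers hydride to the face that gives the 3S carbinol (reagent control; the (S)-catalyst would give 3R).

Step 9
Reactants: 12 (3S)-8-(benzyloxy)-6-bromo-2,2-dimethylchroman-3-ol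
Product: 15 [(3S)-8-(benzyloxy)-3-hydroxy-2,2-dimethylchroman-6-yl]boronic acid, via dilithio species 13 (not isolated), via lithium triisopropoxyborate 14 (not isolated)
Conditions: n-BuLi (2.2 equiv), THF, −78 °C; B(OiPr)3, −78 °C to rt; aq. HCl
Reagents that add atoms: triisopropyl borate, CC(C)OB(OC(C)C)OC(C)C; water, O
Why: Deprotonation of the hydroxyl and bromine–lithium exchange, borylation of the aryllithium and acidic hydrolysis of the borate, none of which touches the carbinol centre.

Step 10
Reactants: 16 7-hydroxy-4H-chromen-4-one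
Product: 17 7-(benzyloxy)-4H-chromen-4-one
Conditions: BnBr, K2CO3, DMF, rt
Reagents that add atoms: benzyl bromide, BrCc1ccccc1
Why: Williamson benzylation of the acidic 7-hydroxyl, which would otherwise protonate the aryl–rhodium intermediate of step 11.

Step 11
Reactants: 15 [(3S)-8-(benzyloxy)-3-hydroxy-2,2-dimethylchroman-6-yl]boronic acid; 17 7-(benzyloxy)-4H-chromen-4-one
Product: 18 (2S)-7-(benzyloxy)-2-[(3S)-8-(benzyloxy)-3-hydroxy-2,2-dimethylchroman-6-yl]chroman-4-one
Conditions: 15 (1.5 equiv), [RhOH(cod)]2 (2.5 mol %), (S)-MeO-F12-BIPHEP [(S)-6,6'-dimethoxy-2,2'-bis[bis(3,4,5-trifluorophenyl)phosphino]biphenyl] (5.5 mol %), toluene/H2O, 40 °C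
Reagents that add atoms: none
Why: Rhodium-catalysed asymmetric 1,4-addition of an arylboronic acid to an enone (Hayashi–Miyaura reaction), in which the aryl–rhodium species bearing the (S)-bisphosphine inserts the C2=C3 bond of the chromone on one face, so that the 2S centre is set by the catalyst and not by the distant 3S carbinol, while base-free hydrolysis of the rhodium enolate avoids ring opening.

Step 12
Reactants: 18 (2S)-7-(benzyloxy)-2-[(3S)-8-(benzyloxy)-3-hydroxy-2,2-dimethylchroman-6-yl]chroman-4-one
Product: 19 (2S)-7-hydroxy-2-[(3S)-3,8-dihydroxy-2,2-dimethyl-3,4-dihydro-2H-chromen-6-yl]-2,3-dihydro-4H-chromen-4-one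
Conditions: H2 (1 atm), Pd/C (10 wt %), EtOAc/MeOH, rt
Reagents that add atoms: none
Why: Hydrogenolysis of the two benzyl aryl ethers under neutral conditions, which should leave the base-sensitive flavanone centre and the carbinol untouched.

## Compound list

1 | 2-(benzyloxy)phenol | Oc1ccccc1OCc1ccccc1 | starting material
2 | 2-(benzyloxy)-4-bromophenol | Oc1ccc(Br)cc1OCc1ccccc1 | intermediate
3 | 1-(allyloxy)-2-(benzyloxy)-4-bromobenzene | C=CCOc1ccc(Br)cc1OCc1ccccc1 | intermediate
4 | 6-allyl-2-(benzyloxy)-4-bromocyclohexa-2,4-dien-1-one | O=C1C(CC=C)C=C(Br)C=C1OCc1ccccc1 | intermediate (not isolated)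
5 | 2-allyl-6-(benzyloxy)-4-bromophenol | Oc1c(CC=C)cc(Br)cc1OCc1ccccc1 | intermediate
6 | ethyl 2-[2-allyl-6-(benzyloxy)-4-bromophenoxy]-2-methylpropanoate | CCOC(=O)C(C)(C)Oc1c(CC=C)cc(Br)cc1OCc1ccccc1 | intermediate (not isolated)
7 | 2-[2-allyl-6-(benzyloxy)-4-bromophenoxy]-2-methylpropanoic acid | OC(=O)C(C)(C)Oc1c(CC=C)cc(Br)cc1OCc1ccccc1 | intermediate
8 | 1,3-dioxoisoindolin-2-yl 2-[2-allyl-6-(benzyloxy)-4-bromophenoxy]-2-methylpropanoate | O=C(ON1C(=O)c2ccccc2C1=O)C(C)(C)Oc1c(CC=C)cc(Br)cc1OCc1ccccc1 | intermediate
9 | 1,3-dioxoisoindolin-2-yl 2-[2-(benzyloxy)-4-bromo-6-(1,2,4-trioxolan-3-ylmethyl)phenoxy]-2-methylpropanoate | O=C(ON1C(=O)c2ccccc2C1=O)C(C)(C)Oc1c(CC2OOCO2)cc(Br)cc1OCc1ccccc1 | intermediate (not isolated)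
10 | 1,3-dioxoisoindolin-2-yl 2-[2-(benzyloxy)-4-bromo-6-(2-oxoethyl)phenoxy]-2-methylpropanoate | O=C(ON1C(=O)c2ccccc2C1=O)C(C)(C)Oc1c(CC=O)cc(Br)cc1OCc1ccccc1 | intermediate
11 | 8-(benzyloxy)-6-bromo-2,2-dimethylchroman-3-one | CC1(C)Oc2c(OCc3ccccc3)cc(Br)cc2CC1=O | intermediate
12 | (3S)-8-(benzyloxy)-6-bromo-2,2-dimethylchroman-3-ol | CC1(C)Oc2c(OCc3ccccc3)cc(Br)cc2C[C@@H]1O | intermediate
13 | lithium (3S)-8-(benzyloxy)-6-lithio-2,2-dimethylchroman-3-olate | CC1(C)Oc2c(OCc3ccccc3)cc([Li])cc2C[C@@H]1O[Li] | intermediate (not isolated)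
14 | lithium triisopropoxy[(3S)-8-(benzyloxy)-3-(lithiooxy)-2,2-dimethylchroman-6-yl]borate | [Li+].CC1(C)Oc2c(OCc3ccccc3)cc([B-](OC(C)C)(OC(C)C)OC(C)C)cc2C[C@@H]1O[Li] | intermediate (not isolated)
15 | [(3S)-8-(benzyloxy)-3-hydroxy-2,2-dimethylchroman-6-yl]boronic acid | CC1(C)Oc2c(OCc3ccccc3)cc(B(O)O)cc2C[C@@H]1O | intermediate
16 | 7-hydroxy-4H-chromen-4-one | O=c1ccoc2cc(O)ccc12 | starting material
17 | 7-(benzyloxy)-4H-chromen-4-one | O=c1ccoc2cc(OCc3ccccc3)ccc12 | intermediate
18 | (2S)-7-(benzyloxy)-2-[(3S)-8-(benzyloxy)-3-hydroxy-2,2-dimethylchroman-6-yl]chroman-4-one | CC1(C)Oc2c(OCc3ccccc3)cc([C@@H]3CC(=O)c4ccc(OCc5ccccc5)cc4O3)cc2C[C@@H]1O | intermediate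
19 | (2S)-7-hydroxy-2-[(3S)-3,8-dihydroxy-2,2-dimethyl-3,4-dihydro-2H-chromen-6-yl]-2,3-dihydro-4H-chromen-4-one | CC1(C)Oc2c(O)cc([C@@H]3CC(=O)c4ccc(O)cc4O3)cc2C[C@@H]1O | target

## Step count and risks

Total step count: 12. Longest linear sequence: 11 steps (steps 1 to 9, then 11 and 12); step 10 is a one-step side branch.

The three steps most likely to fail:

Step 7. Under the basic carbene conditions the arylacetaldehyde may enolise and self-condense faster than the Breslow intermediate forms, or the tertiary radical may leave the radical pair before the ring closes. The fallback sets out from 10 and uses the known chromium-mediated decarboxylative addition of N-acyloxyphthalimides to aldehydes, here intramolecular: CrCl2 (divalent chromium, 4 equiv) and TMSCl in THF/DMF at rt, with aqueous acidic work-up to cleave the silyl ether. This should give racemic 8-(benzyloxy)-6-bromo-2,2-dimethylchroman-3-ol F1 by capture of the α-aryloxy radical as an organochromium species that adds to the aldehyde. Oxidation with Dess–Martin periodinane (NaHCO3, CH2Cl2) then returns to ketone 11.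

Step 11. Facial selectivity may erode on this electron-rich boronic acid, or β-aryloxide elimination from the rhodium enolate may open the pyranone ring. The fallback sets out from 12 and builds the heterocycle by organocatalytic oxa-Michael cyclisation instead of arylating a chromone. Treatment with n-BuLi (2.2 equiv) and then DMF gives (3S)-8-(benzyloxy)-3-hydroxy-2,2-dimethylchroman-6-carbaldehyde F2. Tert-butyl 3-[4-(benzyloxy)-2-hydroxyphenyl]-3-oxopropanoate F3 is made from commercial 1-[4-(benzyloxy)-2-hydroxyphenyl]ethanone with LiHMDS and di-tert-butyl dicarbonate. Knoevenagel condensation of F2 with F3 (piperidine, AcOH, toluene) gives tert-butyl 2-[4-(benzyloxy)-2-hydroxybenzoyl]-3-[(3S)-8-(benzyloxy)-3-hydroxy-2,2-dimethylchroman-6-yl]prop-2-enoate F4. A cinchona-alkaloid-derived bifunctional thiourea (the pseudo-enantiomer that leads to the 2S series) closes it to tert-butyl (2S)-7-(benzyloxy)-2-[(3S)-8-(benzyloxy)-3-hydroxy-2,2-dimethylchroman-6-yl]-4-oxochroman-3-carboxylate F5. Cleavage of the tert-butyl ester and decarboxylation with TsOH in toluene at 80 °C then returns to 18.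

Step 12. Hydrogenolysis may go on to cleave the benzylic C2–O1 bond of the flavanone or reduce its ketone once the benzyl ethers are gone. The fallback sets out from 18 and removes both benzyl groups without hydrogen or metal, by Lewis-acid cleavage with BCl3 and pentamethylbenzene as cation scavenger in CH2Cl2 at −78 °C. It returns directly to 19 and makes no new compound (F0).

## Further compounds

F1 | step 7 | racemic 8-(benzyloxy)-6-bromo-2,2-dimethylchroman-3-ol | CC1(C)Oc2c(OCc3ccccc3)cc(Br)cc2CC1O
F2 | step 11 | (3S)-8-(benzyloxy)-3-hydroxy-2,2-dimethylchroman-6-carbaldehyde | CC1(C)Oc2c(OCc3ccccc3)cc(C=O)cc2C[C@@H]1O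
F3 | step 11 | tert-butyl 3-[4-(benzyloxy)-2-hydroxyphenyl]-3-oxopropanoate | CC(C)(C)OC(=O)CC(=O)c1ccc(OCc2ccccc2)cc1O
F4 | step 11 | tert-butyl 2-[4-(benzyloxy)-2-hydroxybenzoyl]-3-[(3S)-8-(benzyloxy)-3-hydroxy-2,2-dimethylchroman-6-yl]prop-2-enoate (alkene geometry not controlled) | CC1(C)Oc2c(OCc3ccccc3)cc(C=C(C(=O)OC(C)(C)C)C(=O)c3ccc(OCc4ccccc4)cc3O)cc2C[C@@H]1O
F5 | step 11 | tert-butyl (2S)-7-(benzyloxy)-2-[(3S)-8-(benzyloxy)-3-hydroxy-2,2-dimethylchroman-6-yl]-4-oxochroman-3-carboxylate (C3 of the chromanone not defined) | CC1(C)Oc2c(OCc3ccccc3)cc([C@@H]3C(C(=O)OC(C)(C)C)C(=O)c4ccc(OCc5ccccc5)cc4O3)cc2C[C@@H]1O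
F0 | step 12 | none | none
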